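**Retrosynthetic overview**
1. The C6–alkenyl bond is cut last: axial transfer of a geometrically defined (E)-alkenyl group from boron to the peroxycarbenium ion of a 6-methoxy-1,2-dioxane (new step, sets C6).
2. The acetate arm and C3 come from Wittig opening and oxa-Michael re-closure of a 6-methoxy-1,2-dioxan-3-ol (sets C3 trans to C4).
3. That peroxy-lactol is made by cobalt/O2 oxidative ring expansion of a 2-methoxycyclobutanol (four-membered carbocycle to six-membered peroxide), which comes from (R)-1,3-diethylcyclobutene and desymmetrised 3-ethylcyclobutanone (sets C4).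
4. The alkenylboron partner comes from syn-carboboration of (S)-4-ethyloct-1-yne, whose stereocentre is set by asymmetric conjugate addition to methyl (E)-pent-2-enoate.
5. Ring order: cyclobutane (bought), then the 1,2-dioxane by ring expansion in step 4 (opened and re-closed once in step 5); there is no other ring.

Assumption: 3-ethylcyclobutan-1-one is taken as a catalogue building block, and the antipodes of the chiral lithium amide (step 1) and of Tol-BINAP (step 6) are the ones that give the configurations drawn; the absolute sense would be confirmed on the first batch, both antipodes of each reagent being equally available.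

**Route**

Step 1
Reactants: 1 3-ethylcyclobutan-1-one
Product: 3 (R)-3-ethylcyclobut-1-en-1-yl trifluoromethanesulfonate, via lithium enolate 2 (not isolated)
Conditions: C2-symmetric LiN[CH(CH3)Ph]2 (1.15 equiv, the antipode that furnishes (R)-3), LiCl, THF, −100 °C; then PhNTf2, −78 → 0 °C
Reagents that add atoms: N-phenylbis(trifluoromethanesulfonimide), O=S(=O)(N(c1ccccc1)S(=O)(=O)C(F)(F)F)C(F)(F)F
Why: Enantioselective deprotonation of a prochiral 3-substituted cyclobutanone by a chiral lithium amide (Simpkins/Honda-type desymmetrisation) removes one of the two enantiotopic α-protons, so the ring stereocentre (later C4 of the dioxane) is fixed by the side on which the enolate double bond forms, and O-triflation traps it; the few percent of wrong enantiomer later become a diastereomer of 18 that is removed by chromatography.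

Step 2
Reactants: 3 (R)-3-ethylcyclobut-1-en-1-yl trifluoromethanesulfonate
Product: 4 (R)-1,3-diethylcyclobut-1-ene
Conditions: EtMgBr, Fe(acac)3 (5 mol %), THF/NMP, −30 °C
Reagents that add atoms: ethylmagnesium bromide, CC[Mg]Br
Why: Iron-catalysed Kumada-type cross-coupling of an alkenyl triflate with an alkyl Grignard reagent (Fürstner conditions) replaces OTf by ethyl without touching the sp3 stereocentre.

Step 3
Reactants: 4 (R)-1,3-diethylcyclobut-1-ene
Product: 6 (4R)-2,4-diethyl-2-methoxycyclobutan-1-ol, via epoxide 5 (not isolated)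
Conditions: DMDO, acetone, 0 °C; then MeOH, PPTS (cat.), −20 → 0 °C
Reagents that add atoms: dimethyldioxirane, CC1(C)OO1; methanol, CO
Why: Dioxirane epoxidation followed by acid-catalysed methanolysis, which opens the epoxide at the tertiary carbon with inversion to the trans methoxy alcohol; the two new centres are not controlled relative to C4 and need not be, because both are erased in step 4.

Step 4
Reactants: 6 (4R)-2,4-diethyl-2-methoxycyclobutan-1-ol
Product: 8 (4R)-4,6-diethyl-6-methoxy-1,2-dioxan-3-ol, via hydroperoxy aldehyde 7 (not isolated)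
Conditions: Co(acac)2 (20 mol %), O2 (1 atm), CH3CN, 40 °C
Reagents that add atoms: dioxygen, O=O
Why: Cobalt-catalysed aerobic oxidative ring expansion of a cyclobutanol (Ferrié-type): the cobalt alkoxide gives an alkoxy radical, strain-driven β-scission goes to the methoxy-stabilised tertiary radical, O2 is trapped, and the hydroperoxide closes on the aldehyde to the six-membered peroxy-lactol; C4 is untouched and C3/C6 are acetal centres whose configuration does not matter.

Step 5
Reactants: 8 (4R)-4,6-diethyl-6-methoxy-1,2-dioxan-3-ol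
Product: 10 methyl 2-[(3S,4R)-4,6-diethyl-6-methoxy-1,2-dioxan-3-yl]acetate, via hydroperoxy enoate 9 (not isolated)
Conditions: Ph3P=CHCO2Me, CH2Cl2, 0 °C → rt; then Et2NH (0.3 equiv), CF3CH2OH, rt
Reagents that add atoms: methyl (triphenylphosphoranylidene)acetate, COC(=O)C=P(c1ccccc1)(c1ccccc1)c1ccccc1
Why: Wittig olefination of the ring-opened aldehyde tautomer, then amine-catalysed 6-exo oxa-Michael addition of the methoxy hydroperoxide through a chair in which the C4 ethyl and the acceptor are both equatorial (an axial C4 ethyl would clash with the axial group on quaternary C6), giving the 3,4-trans ring, that is 3S.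

Step 6
Reactants: 11 methyl (E)-pent-2-enoate
Product: 12 methyl (3S)-3-ethylheptanoate
Conditions: n-BuMgBr, CuI (1 mol %), Tol-BINAP (1.5 mol %, the antipode that gives (S)-12), t-BuOMe, −40 °C
Reagents that add atoms: butylmagnesium bromide, CCCC[Mg]Br
Why: Copper/Tol-BINAP-catalysed asymmetric conjugate addition of a Grignard reagent to an α,β-unsaturated ester (Feringa/Loh-type), in which the ligand directs butyl to one face of the enoate and sets the S centre.

Step 7
Reactants: 12 methyl (3S)-3-ethylheptanoate
Product: 14 (4S)-4-ethyloct-1-yne, via aldehyde 13 (not isolated)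
Conditions: i-Bu2AlH (1.05 equiv), CH2Cl2, −78 °C; then MeOH, K2CO3, dimethyl (1-diazo-2-oxopropyl)phosphonate, −78 °C → rt
Reagents that add atoms: dimethyl (1-diazo-2-oxopropyl)phosphonate, CC(=O)C(=[N+]=[N-])P(=O)(OC)OC
Why: Partial reduction of the ester to the aldehyde and one-pot Seyferth–Gilbert homologation with the Ohira–Bestmann reagent; the β-stereocentre cannot epimerise.

Step 8
Reactants: 14 (4S)-4-ethyloct-1-yne
Product: 15 2-[(1E,4S)-2,4-diethyloct-1-en-1-yl]-4,4,5,5-tetramethyl-1,3,2-dioxaborolane
Conditions: B2pin2, EtI, CuCl (10 mol %), Xantphos, NaOt-Bu, THF, rt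
Reagents that add atoms: bis(pinacolato)diboron, CC1(C)OB(OC1(C)C)B1OC(C)(C)C(C)(C)O1; iodoethane, CCI
Why: Copper-catalysed carboboration of a terminal alkyne: syn-borylcupration places boron on the terminal carbon and the alkenylcopper is ethylated with retention, so boron and ethyl end up cis (E), which is the geometry the target needs.

Step 9
Reactants: 15 2-[(1E,4S)-2,4-diethyloct-1-en-1-yl]-4,4,5,5-tetramethyl-1,3,2-dioxaborolane
Product: 16 potassium [(1E,4S)-2,4-diethyloct-1-en-1-yl]trifluoroborate
Conditions: KHF2 (aq, 4 equiv), MeOH, rt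
Reagents that add atoms: potassium hydrogen difluoride, [K+].[F-].F
Why: Pinacol boronate to trifluoroborate exchange (Vedejs/Molander procedure) gives a crystalline alkenyl donor with the alkene geometry unchanged.

Step 10
Reactants: 10 methyl 2-[(3S,4R)-4,6-diethyl-6-methoxy-1,2-dioxan-3-yl]acetate; 16 potassium [(1E,4S)-2,4-diethyloct-1-en-1-yl]trifluoroborate
Product: 18 methyl 2-[(3S,4R,6S)-6-[(1E,4S)-2,4-diethyloct-1-en-1-yl]-4,6-diethyl-1,2-dioxan-3-yl]acetate, via alkenyldifluoroborane 17 (not isolated)
Conditions: BF3·OEt2 (2.5 equiv), CH3CN/CH2Cl2, −40 → 0 °C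
Reagents that add atoms: none
Why: Proposed new method: BF3 strips fluoride from 16 to give the alkenyldifluoroborane, which ionises the tertiary peroxyketal C6–OMe of 10 to a peroxycarbenium/methoxyborate ion pair, and the alkenyl group then moves from boron to C6 with retention of alkene geometry (ipso attack through a boron-stabilised β-cation) along the axial trajectory of the half-chair whose C3 and C4 groups are pseudo-equatorial, giving axial alkenyl and equatorial ethyl, that is 6S, from either C6 epimer of 10; the closest known reactions are the Bode-type BF3-mediated addition of potassium alkenyltrifluoroborates to O,O-acetals and the Dussault-type Lewis-acid allylation of peroxyketals, but an sp2 organoboron nucleophile has not been added to a peroxycarbenium ion.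

**Compound list**
1 | 3-ethylcyclobutan-1-one | CCC1CC(=O)C1 | starting material
2 | lithium (R)-3-ethylcyclobut-1-en-1-olate | [Li+].[O-]C1=C[C@H](CC)C1 | intermediate
3 | (R)-3-ethylcyclobut-1-en-1-yl trifluoromethanesulfonate | O=S(=O)(OC1=C[C@H](CC)C1)C(F)(F)F | intermediate
4 | (R)-1,3-diethylcyclobut-1-ene | CCC1=C[C@H](CC)C1 | intermediate
5 | (3R)-1,3-diethyl-5-oxabicyclo[2.1.0]pentane (epoxide of 4, either face) | CCC12C[C@@H](CC)C1O2 | intermediate
6 | (4R)-2,4-diethyl-2-methoxycyclobutan-1-ol (trans OH/OMe, mixture at C1/C2 relative to C4) | OC1[C@H](CC)CC1(CC)OC | intermediate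
7 | (2R)-2-ethyl-4-hydroperoxy-4-methoxyhexanal (mixture at C4) | O=C[C@H](CC)CC(CC)(OC)OO | intermediate
8 | (4R)-4,6-diethyl-6-methoxy-1,2-dioxan-3-ol (mixture at C3 and C6) | CCC1(OC)C[C@@H](CC)C(O)OO1 | intermediate
9 | methyl (2E,4R)-4-ethyl-6-hydroperoxy-6-methoxyoct-2-enoate (mixture at C6) | COC(=O)/C=C/[C@H](CC)CC(CC)(OC)OO | intermediate
10 | methyl 2-[(3S,4R)-4,6-diethyl-6-methoxy-1,2-dioxan-3-yl]acetate (mixture at C6) | COC1(CC)C[C@@H](CC)[C@H](CC(=O)OC)OO1 | intermediate
11 | methyl (E)-pent-2-enoate | CC/C=C/C(=O)OC | starting material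
12 | methyl (3S)-3-ethylheptanoate | CCCC[C@H](CC)CC(=O)OC | intermediate
13 | (3S)-3-ethylheptanal | CCCC[C@H](CC)CC=O | intermediate
14 | (4S)-4-ethyloct-1-yne | CCCC[C@H](CC)CC#C | intermediate
15 | 2-[(1E,4S)-2,4-diethyloct-1-en-1-yl]-4,4,5,5-tetramethyl-1,3,2-dioxaborolane | CCCC[C@H](CC)C/C(=C/B1OC(C)(C)C(C)(C)O1)CC | intermediate
16 | potassium [(1E,4S)-2,4-diethyloct-1-en-1-yl]trifluoroborate | CCCC[C@H](CC)C/C(=C/[B-](F)(F)F)CC.[K+] | intermediate
17 | [(1E,4S)-2,4-diethyloct-1-en-1-yl]difluoroborane | CCCC[C@H](CC)C/C(=C/B(F)F)CC | intermediate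
18 | methyl 2-[(3S,4R,6S)-6-[(1E,4S)-2,4-diethyloct-1-en-1-yl]-4,6-diethyl-1,2-dioxan-3-yl]acetate | CCCC[C@H](CC)C/C(=C/[C@]1(CC)C[C@@H](CC)[C@H](CC(=O)OC)OO1)CC | target

**Step count**
Total: 10 steps. Longest linear sequence: 6 steps (1, 2, 3, 4, 5, 10); the side chain takes 4 steps (6–9) before the union.

**Three steps most likely to fail**

Step 10 (the new alkenylation). The peroxycarbenium ion may lose a proton to an enol peroxide or fragment. A long-lived β-boryl cation could scramble the alkene geometry. The centre being made is quaternary and hindered. The fallback uses known reactions only; it sets out from 9 and 15 and comes back at 18. The Wittig product 9 is not cyclised but reduced in the flask with Me2S to methyl (2E,4R)-4-ethyl-6-oxooct-2-enoate F2. Boronate 15 is iodinated with retention (NaOH, I2) to (1E,4S)-2,4-diethyl-1-iodooct-1-ene F3, which is lithiated (t-BuLi, −78 °C) to [(1E,4S)-2,4-diethyloct-1-en-1-yl]lithium F4. F4 adds to the ketone of F2 (LaCl3·2LiCl as additive) to give methyl (2E,4R,7E,10S)-4,6,8,10-tetraethyl-6-hydroxytetradeca-2,7-dienoate F5 as both C6 epimers. Acid-catalysed perhydrolysis (50% H2O2, cat. H2SO4) gives methyl (2E,4R,7E,10S)-4,6,8,10-tetraethyl-6-hydroperoxytetradeca-2,7-dienoate F6. Et2NH in CF3CH2OH closes the ring by oxa-Michael addition to 18 together with its C6 epimer methyl 2-[(3S,4R,6R)-6-[(1E,4S)-2,4-diethyloct-1-en-1-yl]-4,6-diethyl-1,2-dioxan-3-yl]acetate F7, which is separated by chromatography. The price is no control at C6 and a risk of allylic transposition in the perhydrolysis.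

Step 4 (ring expansion). The cobalt catalyst may decompose the methoxy hydroperoxide, or the aldehyde tautomer may be over-oxidised. The fallback sets out from 4 and comes back at 8: ozonolysis of 4 in CH2Cl2/MeOH at −78 °C without reductive work-up. The ketone oxide forms on the ethyl-bearing carbon and is trapped by methanol, giving 7 and hence 8 directly and by-passing 6. No new compound is made.

Step 3 (epoxide methanolysis). The cyclobutene oxide can undergo acid-induced ring contraction to a cyclopropanecarbaldehyde instead of solvolysis. The fallback sets out from 4 and comes back at 6: methoxymercuration (Hg(OAc)2, MeOH) gives acetoxy[(4R)-2,4-diethyl-2-methoxycyclobutyl]mercury F1 through a mercurinium ion that does not rearrange, and oxidative demercuration (NaBH4, O2, DMF) then gives 6.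

**Further compounds**
F1 | step 3 | acetoxy[(4R)-2,4-diethyl-2-methoxycyclobutyl]mercury | CC(=O)O[Hg]C1[C@H](CC)CC1(CC)OC
F0 | step 4 | none | none
F2 | step 10 | methyl (2E,4R)-4-ethyl-6-oxooct-2-enoate | CCC(=O)C[C@@H](CC)/C=C/C(=O)OC
F3 | step 10 | (1E,4S)-2,4-diethyl-1-iodooct-1-ene | CCCC[C@H](CC)C/C(=C/I)CC
F4 | step 10 | [(1E,4S)-2,4-diethyloct-1-en-1-yl]lithium | CCCC[C@H](CC)C/C(=C/[Li])CC
F5 | step 10 | methyl (2E,4R,7E,10S)-4,6,8,10-tetraethyl-6-hydroxytetradeca-2,7-dienoate | CCCC[C@H](CC)C/C(CC)=C/C(O)(CC)C[C@@H](CC)/C=C/C(=O)OC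
F6 | step 10 | methyl (2E,4R,7E,10S)-4,6,8,10-tetraethyl-6-hydroperoxytetradeca-2,7-dienoate | CCCC[C@H](CC)C/C(CC)=C/C(OO)(CC)C[C@@H](CC)/C=C/C(=O)OC
F7 | step 10 | methyl 2-[(3S,4R,6R)-6-[(1E,4S)-2,4-diethyloct-1-en-1-yl]-4,6-diethyl-1,2-dioxan-3-yl]acetate | CCCC[C@H](CC)C/C(=C/[C@@]1(CC)C[C@@H](CC)[C@H](CC(=O)OC)OO1)CC
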